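**Plan**

- Numbering: C1 lactone carbonyl, C2–C7 triene, C8 quaternary carbon, ring A = C9–C14 (OMe at C11, carbamate at C13), ring B = C8, C9, C14–C17 (C15=C16), C18–C21 diene, C22–C27 chain with lactone oxygen O23.
- Retrosynthetic cuts, in order: C5–C6 (ring-closing Suzuki coupling of the 16-membered lactone), C2=C3 (Horner–Wadsworth–Emmons), C19–CH3 and C19–C20 (two couplings on a C18=CBr2 unit), O23–C1 (ester), C17–C18 ([2,3]-Wittig shift from a C15 alcohol), and last C9–C10 plus C13–C14 (Diels–Alder).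
- Enabling feature: ring A carries oxygen at C11 and C13 and is cis-fused across C9–C14 to ring B, whose C8 holds a methyl group and the C7 carbon and whose C15 can be a carbonyl. That is the adduct of a 1,3-dioxygenated butadiene (C10–C13) with one of the two mirror-related alkenes of a 4-methyl-4-carboxy cyclohexa-2,5-dienone (C8 prochiral).
- Forward: ring B comes from benzoic acid; ring A is closed on it by the catalytic Diels–Alder reaction; the C20–C27 chain (from D-alaninal by two crotylborations) is joined at C19–C20; the macrolactone ring is closed last between C5 and C6.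
- Stereochemistry: C8, C9, C13, C14 from the cycloaddition (chiral boron cation, endo mode, approach on the ester face); C11 and C15 from substrate-controlled hydride additions; C17 by suprafacial transfer from C15; C26 from D-alanine; C22–C25 from reagent-controlled crotylborations; alkene geometries from stereospecific couplings and olefinations.

Key step: step 6

Conventions and assumption
- β is the face of the bicyclic core that carries H9 and H14; α is the opposite face. In the target, 11-OMe, 13-O, C7 (on C8) and C18 (on C17) are α, and the C8 methyl is β.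
- Assumption: the (S)-configured oxazaborolidinium cation is taken to select the enantiotopic alkene that gives the C8 configuration drawn; if the sense of induction is the opposite one, the (R) cation is used and nothing else changes.
- Starting materials 1, 6, 7, 21 and 38 and all reagents named are commercial.

**Ring B dienophile**

Step 1
Reactants: 1 benzoic acid
Product: 3 1-methylcyclohexa-2,5-diene-1-carboxylic acid, via dilithium Birch dianion 2 (not isolated)
Conditions: Li, NH3(l)/THF, −78 °C; MeI, −78 °C → rt; aq. HCl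
Reagents that add atoms: iodomethane, CI
Why: Birch reduction of the benzoate gives the cross-conjugated dianion 2, whose C1 carbanion is methylated by MeI (Birch reductive alkylation), the 2,5-diene pattern being fixed by protonation at C4.

Step 2
Reactants: 3 1-methylcyclohexa-2,5-diene-1-carboxylic acid
Product: 4 methyl 1-methylcyclohexa-2,5-diene-1-carboxylate
Conditions: MeI, K2CO3, DMF, rt
Reagents that add atoms: iodomethane, CI
Why: SN2 O-alkylation of the carboxylate under non-acidic conditions avoids acid-promoted migration of the skipped diene.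

Step 3
Reactants: 4 methyl 1-methylcyclohexa-2,5-diene-1-carboxylate
Product: 5 methyl 1-methyl-4-oxocyclohexa-2,5-diene-1-carboxylate
Conditions: Rh2(cap)4 (dirhodium tetracaprolactamate, 1 mol %), t-BuOOH (70 % aq., 5 equiv), K2CO3 (cat.), CH2Cl2, rt
Reagents that add atoms: tert-butyl hydroperoxide, CC(C)(C)OO
Why: the doubly allylic C4 methylene has the weakest C–H bond and is oxidised to the ketone by tert-butylperoxyl radicals generated at the dirhodium catalyst (catalytic allylic oxidation), while the quaternary carbon blocks aromatisation.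

**Diene**

Step 4
Reactants: 6 (E)-4-methoxybut-3-en-2-one; 7 4-methoxybenzyl alcohol
Product: 8 (E)-4-[(4-methoxybenzyl)oxy]but-3-en-2-one
Conditions: pyridinium p-toluenesulfonate (cat.), toluene, 80 °C, reduced pressure (removal of MeOH)
Reagents that add atoms: none
Why: acid-catalysed conjugate addition of the alcohol and loss of methanol (vinylogous transesterification) is driven by removal of methanol and gives the more stable E enol ether.

Step 5
Reactants: 8 (E)-4-[(4-methoxybenzyl)oxy]but-3-en-2-one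
Product: 9 (E)-1-[(4-methoxybenzyl)oxy]-3-(triisopropylsilyloxy)buta-1,3-diene
Conditions: i-Pr3SiOTf, Et3N, Et2O, 0 °C
Reagents that add atoms: triisopropylsilyl trifluoromethanesulfonate, CC(C)[Si](C(C)C)(C(C)C)OS(=O)(=O)C(F)(F)F
Why: soft enolisation of the methyl ketone, the only enolisable position, and O-silylation give the 2-silyloxy diene (silyl enol ether formation), the bulky TIPS group being chosen for stability towards the acidic catalyst of step 6.

**Ring A and core**

Step 6
Reactants: 5 methyl 1-methyl-4-oxocyclohexa-2,5-diene-1-carboxylate; 9 (E)-1-[(4-methoxybenzyl)oxy]-3-(triisopropylsilyloxy)buta-1,3-diene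
Product: 10 cis-fused adduct (ring A: C11=C12 TIPS enol ether, 13α-OPMB; ring B: C15 ketone, C16=C17, C8 β-methyl and α-CO2Me; H9 and H14 β)
Conditions: (S)-3,3-diphenyl-1-(o-tolyl)tetrahydropyrrolo[1,2-c][1,3,2]oxazaborole protonated with Tf2NH (oxazaborolidinium triflimide, 20 mol %), 9 (1.5 equiv), CH2Cl2, −78 °C; Et3N quench
Reagents that add atoms: none
Why: The boron cation binds the C15 carbonyl of 5 and lowers its LUMO, and diene 9 adds across one C=C in a concerted but asynchronous normal-demand Diels–Alder reaction in which the nucleophilic CH2 terminus (C10) bonds to the β-carbon C9 ahead of C13–C14 bond formation. The closest known reaction type is the oxazaborolidinium-catalysed enantioselective Diels–Alder reaction of quinone-type and cyclohexa-2,5-dienone dienophiles with silyloxy dienes, together with Lewis-acid-promoted additions of 1-alkoxy-3-silyloxybutadienes to 4,4-disubstituted cyclohexadienones. Ring A closes as a cyclohexene by suprafacial [4+2] cycloaddition, both new bonds forming on the same face of the ring B alkene, hence the cis C9/C14 fusion. C13 follows from the endo orientation of the E-alkoxy diene (13-OPMB cis to the C14–C15 bond), the C8/C9 relationship from diene approach on the face of the planar ester and away from the C8 methyl, and the absolute configuration at C8 from the catalyst, which shields one of the two enantiotopic alkene/face combinations through its coordination to one carbonyl lone pair. The step needs regioselectivity (secured by the matched polarisation of the 1,3-dioxygenated diene and the enone), enantiotopos selectivity (chiral cation), face selectivity (ester versus methyl) and mono-addition (the adduct enone is more hindered and no longer cross-conjugated; low temperature). The TIPS enol ether is used because it resists silyl transfer to the triflimide counter-ion, which would otherwise open an achiral background pathway.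

Step 7
Reactants: 10 cis-fused adduct
Product: 11 C11 ketone (13α-OPMB; C15 enone; C8 β-methyl and α-CO2Me)
Conditions: n-Bu4NF, AcOH (1:1), THF, −40 → 0 °C
Reagents that add atoms: none
Why: fluoride cleaves the Si–O bond and acetic acid protonates the enolate at C12 faster than it can expel the C13 alkoxide (buffered protodesilylation of a silyl enol ether), so no stereocentre is formed or touched.

Step 8
Reactants: 11 C11 ketone
Product: 12 11α-alcohol
Conditions: NaBH4, MeOH/CH2Cl2 (1:1), −78 °C
Reagents that add atoms: none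
Why: at −78 °C borohydride reduces the saturated C11 ketone much faster than the conjugated C15 ketone or the ester (chemoselective NaBH4 reduction), and axial attack from the β face of the ring A chair, in which 13-OPMB and the C9–C8 bond are equatorial, gives the equatorial 11α-alcohol cis to the C13 oxygen.

Step 9
Reactants: 12 11α-alcohol
Product: 13 11α-methyl ether
Conditions: Me3OBF4, 1,8-bis(dimethylamino)naphthalene, CH2Cl2, rt
Reagents that add atoms: trimethyloxonium tetrafluoroborate, C[O+](C)C.F[B-](F)(F)F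
Why: Meerwein-salt O-methylation with a non-nucleophilic amine base proceeds with retention at C11 and avoids the enolate chemistry (β-elimination of the C13 ether, C14 epimerisation) that a strong base would trigger.

Step 10
Reactants: 13 11α-methyl ether
Product: 14 7,15α-diol (C7 CH2OH; 15α-OH; C16=C17)
Conditions: i-Bu2AlH (5 equiv), CH2Cl2, −78 → −20 °C; aq. potassium sodium tartrate
Reagents that add atoms: none
Why: i-Bu2AlH reduces the enone in the 1,2 sense and the ester to the primary alcohol, and hydride reaches C15 from the convex β face because C10 of ring A sits axial on the α face of ring B, giving the 15α-alcohol (substrate-controlled carbonyl reduction).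

Step 11
Reactants: 14 7,15α-diol
Product: 15 7-O-TBS 15α-alcohol
Conditions: t-BuMe2SiCl, imidazole, CH2Cl2, 0 °C
Reagents that add atoms: tert-butyldimethylsilyl chloride, CC(C)(C)[Si](C)(C)Cl
Why: silylation with the bulky chlorosilane discriminates the primary C7 hydroxyl from the pseudoaxial secondary allylic C15 hydroxyl on steric grounds (selective silyl ether formation).

Step 12
Reactants: 15 7-O-TBS 15α-alcohol
Product: 16 15α-O-(tributylstannylmethyl) ether
Conditions: KH, Bu3SnCH2I, THF, 0 °C → rt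
Reagents that add atoms: tributyl(iodomethyl)stannane, CCCC[Sn](CI)(CCCC)CCCC
Why: Williamson alkylation of the potassium alkoxide with the iodomethylstannane gives the ether needed for the Still–Wittig rearrangement with the C15 configuration retained.

Step 13
Reactants: 16 15α-O-(tributylstannylmethyl) ether
Product: 18 17α-(hydroxymethyl) C15=C16 alkene (7-OTBS; 11α-OMe; 13α-OPMB), via 15α-lithiomethyl ether 17 (not isolated)
Conditions: n-BuLi, THF, −78 °C
Reagents that add atoms: none
Why: tin–lithium exchange gives the α-alkoxymethyllithium 17, which undergoes the [2,3]-sigmatropic Still–Wittig shift suprafacially across C15–C16–C17, so the new C17–C18 bond forms on the α face from which the pseudoaxial C15–O bond departs, setting C17 and moving the alkene to C15=C16.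

Step 14
Reactants: 18 17α-(hydroxymethyl) C15=C16 alkene
Product: 19 C18 aldehyde (17α-formyl)
Conditions: Dess–Martin periodinane, NaHCO3, CH2Cl2, 0 °C
Reagents that add atoms: none
Why: Dess–Martin oxidation under bicarbonate buffering gives the aldehyde without epimerising C17 or moving the β,γ-alkene into conjugation.

Step 15
Reactants: 19 C18 aldehyde
Product: 20 C18=C19 gem-dibromoalkene
Conditions: CBr4, PPh3, Zn, CH2Cl2, rt (ylide preformed); then 19, 0 °C
Reagents that add atoms: tetrabromomethane, BrC(Br)(Br)Br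
Why: Wittig-type dibromomethylenation (first stage of the Corey–Fuchs sequence) with the zinc-generated ylide is neutral enough to leave C17, the TBS ether and the PMB ether intact.

**C20–C27 chain**

Step 16
Reactants: 21 N-Boc-D-alaninal
Product: 22 tert-butyl N-[(2R,3S,4S)-3-hydroxy-4-methylhex-5-en-2-yl]carbamate
Conditions: (E)-but-2-ene, KOt-Bu, n-BuLi, THF, −78 → −45 °C; (−)-Ipc2BOMe, −78 °C; BF3·OEt2; then 21, −78 °C; NaOH, H2O2
Reagents that add atoms: (E)-but-2-ene, C/C=C/C
Why: Brown crotylboration through a chair six-membered transition state, in which the E-crotyl unit gives the 24,25-anti pair and the Ipc ligands from (−)-Ipc2BOMe direct attack to the Si face of the aldehyde in line with its Felkin–Anh preference, giving 25S anti to the D-alanine-derived C26 nitrogen.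

Step 17
Reactants: 22 tert-butyl N-[(2R,3S,4S)-3-hydroxy-4-methylhex-5-en-2-yl]carbamate
Product: 24 N-[(2R,3S,4S)-3-hydroxy-4-methylhex-5-en-2-yl]acetamide, via amino alcohol hydrochloride 23 (not isolated)
Conditions: HCl (4 M in dioxane), 0 °C → rt; concentrate; Ac2O, aq. NaHCO3/EtOAc, 0 °C
Reagents that add atoms: acetic anhydride, CC(=O)OC(C)=O
Why: acidolysis removes the Boc group (loss of isobutene and CO2) and the liberated amine is acetylated selectively over the hindered secondary alcohol under Schotten–Baumann conditions.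

Step 18
Reactants: 24 N-[(2R,3S,4S)-3-hydroxy-4-methylhex-5-en-2-yl]acetamide
Product: 25 N-[(2R,3S,4S)-3-(tert-butyldimethylsilyloxy)-4-methylhex-5-en-2-yl]acetamide
Conditions: t-BuMe2SiOTf, 2,6-lutidine, CH2Cl2, −78 → 0 °C
Reagents that add atoms: tert-butyldimethylsilyl trifluoromethanesulfonate, CC(C)(C)[Si](C)(C)OS(=O)(=O)C(F)(F)F
Why: the silyl triflate silylates the hindered C25 hydroxyl in the presence of the secondary amide (silyl ether formation).

Step 19
Reactants: 25 N-[(2R,3S,4S)-3-(tert-butyldimethylsilyloxy)-4-methylhex-5-en-2-yl]acetamide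
Product: 26 N-[(2R,3S,4R)-3-(tert-butyldimethylsilyloxy)-4-methyl-5-oxopentan-2-yl]acetamide
Conditions: O3, CH2Cl2, −78 °C; PPh3, −78 °C → rt
Reagents that add atoms: ozone, [O-][O+]=O
Why: ozonolysis with reductive work-up cleaves the terminal alkene to the C23 aldehyde, which is used at once so that C24 does not epimerise.

Step 20
Reactants: 26 N-[(2R,3S,4R)-3-(tert-butyldimethylsilyloxy)-4-methyl-5-oxopentan-2-yl]acetamide
Product: 27 N-[(2R,3S,4S,5R,6R)-3-(tert-butyldimethylsilyloxy)-5-hydroxy-4,6-dimethyloct-7-en-2-yl]acetamide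
Conditions: (E)-but-2-ene, KOt-Bu, n-BuLi, THF, −78 → −45 °C; (+)-Ipc2BOMe, −78 °C; BF3·OEt2; then 26, −78 °C; NaOH, H2O2
Reagents that add atoms: (E)-but-2-ene, C/C=C/C
Why: second Brown crotylboration, in which the E-crotyl reagent from (+)-Ipc2BOMe attacks the Re face through the chair transition state and gives the 22,23-anti and 23,24-syn (Felkin) relationships in the matched sense with the C24 methyl stereocentre.

Step 21
Reactants: 27 N-[(2R,3S,4S,5R,6R)-3-(tert-butyldimethylsilyloxy)-5-hydroxy-4,6-dimethyloct-7-en-2-yl]acetamide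
Product: 28 (3R,4R,5S,6S,7R)-7-acetamido-6-(tert-butyldimethylsilyloxy)-3,5-dimethyloct-1-en-4-yl 2-(diethoxyphosphoryl)acetate
Conditions: (EtO)2P(O)CH2CO2H, N,N′-dicyclohexylcarbodiimide, 4-(dimethylamino)pyridine (cat.), CH2Cl2, 0 °C → rt
Reagents that add atoms: 2-(diethoxyphosphoryl)acetic acid, CCOP(=O)(CC(=O)O)OCC
Why: carbodiimide activation of the phosphonoacetic acid, which reacts through a highly electrophilic phosphonoketene, acylates the hindered C23 hydroxyl (Steglich-type esterification) while the amide N–H does not compete.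

Step 22
Reactants: 28 C23 phosphonoacetate with terminal alkene
Product: 29 (1E,3R,4R,5S,6S,7R)-7-acetamido-6-(tert-butyldimethylsilyloxy)-3,5-dimethyl-1-(4,4,5,5-tetramethyl-1,3,2-dioxaborolan-2-yl)oct-1-en-4-yl 2-(diethoxyphosphoryl)acetate
Conditions: vinylboronic acid pinacol ester (3 equiv), second-generation Grubbs catalyst (H2IMes)(PCy3)Cl2Ru=CHPh (5 mol %), CH2Cl2, 40 °C
Reagents that add atoms: 4,4,5,5-tetramethyl-2-vinyl-1,3,2-dioxaborolane, C=CB1OC(C)(C)C(C)(C)O1
Why: olefin cross-metathesis of the monosubstituted alkene with the vinylboronate releases ethene and gives the E-alkenylboronate under thermodynamic control, which fixes the C20=C21 geometry.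

**Union and macrocycle**

Step 23
Reactants: 20 C18=C19 gem-dibromoalkene; 29 C20 alkenylboronate
Product: 30 19-bromo-(18Z,20E)-diene (core joined to the C20–C27 chain)
Conditions: Pd(PPh3)4 (10 mol %), TlOEt (1.5 equiv), THF/H2O (3:1), rt
Reagents that add atoms: none
Why: Suzuki–Miyaura coupling of a 1,1-dibromoalkene occurs selectively at the bromide trans to the bulky C17 substituent, where oxidative addition to zerovalent palladium is faster, with retention at both partners.

Step 24
Reactants: 30 19-bromo-(18Z,20E)-diene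
Product: 31 19-methyl-(18E,20E)-diene
Conditions: Me2Zn (4 equiv), Pd(P(t-Bu)3)2 (5 mol %), THF, 0 °C → rt
Reagents that add atoms: dimethylzinc, C[Zn]C
Why: Negishi methylation with the bulky-phosphine catalyst replaces the remaining bromide with retention of alkene geometry and gives the 18E trisubstituted alkene, excess Me2Zn covering the amide N–H and the acidic phosphonoacetate C–H.

Step 25
Reactants: 31 19-methyl-(18E,20E)-diene
Product: 32 13α-alcohol
Conditions: 2,3-dichloro-5,6-dicyano-1,4-benzoquinone, CH2Cl2/pH 7 NaH2PO4–Na2HPO4 buffer (10:1), 0 °C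
Reagents that add atoms: none
Why: the electron-rich PMB ether is cleaved oxidatively through a benzylic oxocarbenium ion that water hydrolyses, the buffer protecting the silyl ethers and the diene.

Step 26
Reactants: 32 13α-alcohol
Product: 34 13α-carbamate, via N-trichloroacetyl carbamate 33 (not isolated)
Conditions: Cl3CC(O)NCO, CH2Cl2, 0 °C; neutral Al2O3, rt
Reagents that add atoms: trichloroacetyl isocyanate, O=C=NC(=O)C(Cl)(Cl)Cl
Why: the only free hydroxyl adds to the highly electrophilic acyl isocyanate and the N-trichloroacetyl group is then hydrolysed on neutral alumina (carbamate formation via an acyl isocyanate), amide N–H groups being unreactive at 0 °C.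

Step 27
Reactants: 34 13α-carbamate
Product: 35 C7 primary alcohol
Conditions: HF·pyridine, pyridine, THF, 0 °C
Reagents that add atoms: none
Why: buffered HF·pyridine cleaves the primary silyl ether much faster than the C25 secondary TBS ether, which is flanked by two branched carbons (selective desilylation).

Step 28
Reactants: 35 C7 primary alcohol
Product: 36 C7 aldehyde
Conditions: Dess–Martin periodinane, NaHCO3, CH2Cl2, 0 °C → rt
Reagents that add atoms: none
Why: Dess–Martin oxidation gives the non-enolisable aldehyde on the quaternary C8 without touching carbamate, amide or phosphonate.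

Step 29
Reactants: 36 C7 aldehyde
Product: 37 (6E)-C6 pinacol alkenylboronate
Conditions: CrCl2 (8 equiv), Cl2CHB(pin) (2 equiv), LiI (4 equiv), THF, rt
Reagents that add atoms: 2-(dichloromethyl)-4,4,5,5-tetramethyl-1,3,2-dioxaborolane, ClC(Cl)B1OC(C)(C)C(C)(C)O1
Why: Takai–Utimoto olefination, in which the geminal dichromium species formed from the dihalomethylboronate and divalent chromium adds to the aldehyde and eliminates to the E-alkenylboronate while tolerating carbamate, amide and phosphonate.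

Step 30
Reactants: 38 but-2-yn-1-ol
Product: 40 (Z)-3-iodobut-2-en-1-ol, via cyclic alkenylalanate 39 (not isolated)
Conditions: NaAlH2(OCH2CH2OCH3)2, THF, 0 °C → rt; I2, −78 °C
Reagents that add atoms: iodine, II
Why: hydroxyl-directed trans-hydroalumination places aluminium at C3 in the cyclic alanate 39 and iodinolysis with retention gives the Z-iodide (hydroalumination–iodination of a propargylic alcohol).

Step 31
Reactants: 40 (Z)-3-iodobut-2-en-1-ol
Product: 41 (Z)-3-iodobut-2-enal
Conditions: activated MnO2, CH2Cl2, rt, dark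
Reagents that add atoms: none
Why: MnO2 oxidises the allylic alcohol under neutral conditions without Z/E isomerisation, and the aldehyde is used directly.

Step 32
Reactants: 37 (6E)-C6 pinacol alkenylboronate; 41 (Z)-3-iodobut-2-enal
Product: 42 seco compound (O23 (2E,4Z)-5-iodohexa-2,4-dienoate; C6 boronate)
Conditions: LiCl, i-Pr2NEt, MeCN, rt
Reagents that add atoms: none
Why: Horner–Wadsworth–Emmons olefination under Masamune–Roush conditions gives the 2E-enoate while the mild base leaves the carbamate, the boronate and the Z-iodide untouched.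

Step 33
Reactants: 42 seco compound
Product: 43 25-O-TBS superstolide A
Conditions: Pd(PPh3)4 (20 mol %), TlOEt (3 equiv), THF/H2O (4:1), 1 mM, rt
Reagents that add atoms: none
Why: intramolecular Suzuki–Miyaura coupling at high dilution joins C5 and C6 with retention of both alkene geometries and closes the 16-membered lactone ring (macrocyclisation by sp2–sp2 cross-coupling), TlOEt making transmetalation fast at room temperature.

Step 34
Reactants: 43 25-O-TBS superstolide A
Product: 44 superstolide A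
Conditions: HF·pyridine, THF, 0 °C → rt
Reagents that add atoms: none
Why: the last silyl ether is cleaved by fluoride under mildly acidic conditions, which avoid acyl migration from O23 to O25, to give the target.

**Compound list**

1 | benzoic acid | OC(=O)c1ccccc1 | starting material
2 | dilithium (cyclohexa-2,5-dien-1-ylidene)methanediolate (Birch dianion) | [Li+].[Li+].[O-]C([O-])=C1C=CCC=C1 | intermediate
3 | 1-methylcyclohexa-2,5-diene-1-carboxylic acid | CC1(C(=O)O)C=CCC=C1 | intermediate
4 | methyl 1-methylcyclohexa-2,5-diene-1-carboxylate | COC(=O)C1(C)C=CCC=C1 | intermediate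
5 | methyl 1-methyl-4-oxocyclohexa-2,5-diene-1-carboxylate | COC(=O)C1(C)C=CC(=O)C=C1 | intermediate
6 | (E)-4-methoxybut-3-en-2-one | CO/C=C/C(C)=O | starting material
7 | 4-methoxybenzyl alcohol | COc1ccc(CO)cc1 | starting material
8 | (E)-4-[(4-methoxybenzyl)oxy]but-3-en-2-one | CC(=O)/C=C/OCc1ccc(OC)cc1 | intermediate
9 | (E)-1-[(4-methoxybenzyl)oxy]-3-(triisopropylsilyloxy)buta-1,3-diene | C=C(O[Si](C(C)C)(C(C)C)C(C)C)/C=C/OCc1ccc(OC)cc1 | intermediate
10 | cis-fused adduct: C11=C12 TIPS enol ether, 13α-OPMB, C15 ketone, C16=C17, C8 β-methyl and α-CO2Me, H9 and H14 β | CC(C)[Si](C(C)C)(C(C)C)OC1=C[C@H](OCc3ccc(OC)cc3)[C@@H]2C(=O)C=C[C@](C)(C(=O)OC)[C@@H]2C1 | intermediate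
11 | C11 ketone: as 10 with C11=O and C12 H2 | O=C1C[C@H](OCc3ccc(OC)cc3)[C@@H]2C(=O)C=C[C@](C)(C(=O)OC)[C@@H]2C1 | intermediate
12 | 11α-alcohol (11-OH cis to 13-OPMB) | O[C@@H]1C[C@H](OCc3ccc(OC)cc3)[C@@H]2C(=O)C=C[C@](C)(C(=O)OC)[C@@H]2C1 | intermediate
13 | 11α-methyl ether | CO[C@@H]1C[C@H](OCc3ccc(OC)cc3)[C@@H]2C(=O)C=C[C@](C)(C(=O)OC)[C@@H]2C1 | intermediate
14 | 7,15α-diol: C8 α-CH2OH, 15α-OH, C16=C17 | CO[C@@H]1C[C@H](OCc3ccc(OC)cc3)[C@@H]2[C@H](O)C=C[C@](C)(CO)[C@@H]2C1 | intermediate
15 | 7-O-TBS 15α-alcohol | CO[C@@H]1C[C@H](OCc3ccc(OC)cc3)[C@@H]2[C@H](O)C=C[C@](C)(CO[Si](C)(C)C(C)(C)C)[C@@H]2C1 | intermediate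
16 | 15α-O-(tributylstannylmethyl) ether | CO[C@@H]1C[C@H](OCc3ccc(OC)cc3)[C@@H]2[C@H](OC[Sn](CCCC)(CCCC)CCCC)C=C[C@](C)(CO[Si](C)(C)C(C)(C)C)[C@@H]2C1 | intermediate
17 | 15α-O-(lithiomethyl) ether | CO[C@@H]1C[C@H](OCc3ccc(OC)cc3)[C@@H]2[C@H](OC[Li])C=C[C@](C)(CO[Si](C)(C)C(C)(C)C)[C@@H]2C1 | intermediate
18 | 17α-(hydroxymethyl) C15=C16 alkene (H17 β) | CO[C@@H]1C[C@H](OCc3ccc(OC)cc3)[C@@H]2C=C[C@H](CO)[C@](C)(CO[Si](C)(C)C(C)(C)C)[C@@H]2C1 | intermediate
19 | C18 aldehyde (17α-formyl) | CO[C@@H]1C[C@H](OCc3ccc(OC)cc3)[C@@H]2C=C[C@H](C=O)[C@](C)(CO[Si](C)(C)C(C)(C)C)[C@@H]2C1 | intermediate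
20 | C18=C19 gem-dibromoalkene | CO[C@@H]1C[C@H](OCc3ccc(OC)cc3)[C@@H]2C=C[C@H](C=C(Br)Br)[C@](C)(CO[Si](C)(C)C(C)(C)C)[C@@H]2C1 | intermediate
21 | N-Boc-D-alaninal, tert-butyl N-[(2R)-1-oxopropan-2-yl]carbamate | O=C[C@@H](C)NC(=O)OC(C)(C)C | starting material
22 | tert-butyl N-[(2R,3S,4S)-3-hydroxy-4-methylhex-5-en-2-yl]carbamate | C=C[C@H](C)[C@H](O)[C@@H](C)NC(=O)OC(C)(C)C | intermediate
23 | (2R,3S,4S)-3-hydroxy-4-methylhex-5-en-2-aminium chloride | C=C[C@H](C)[C@H](O)[C@@H](C)[NH3+].[Cl-] | intermediate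
24 | N-[(2R,3S,4S)-3-hydroxy-4-methylhex-5-en-2-yl]acetamide | C=C[C@H](C)[C@H](O)[C@@H](C)NC(C)=O | intermediate
25 | N-[(2R,3S,4S)-3-(tert-butyldimethylsilyloxy)-4-methylhex-5-en-2-yl]acetamide | C=C[C@H](C)[C@H](O[Si](C)(C)C(C)(C)C)[C@@H](C)NC(C)=O | intermediate
26 | N-[(2R,3S,4R)-3-(tert-butyldimethylsilyloxy)-4-methyl-5-oxopentan-2-yl]acetamide | O=C[C@H](C)[C@H](O[Si](C)(C)C(C)(C)C)[C@@H](C)NC(C)=O | intermediate
27 | N-[(2R,3S,4S,5R,6R)-3-(tert-butyldimethylsilyloxy)-5-hydroxy-4,6-dimethyloct-7-en-2-yl]acetamide | C=C[C@@H](C)[C@H]([C@H](C)[C@H](O[Si](C)(C)C(C)(C)C)[C@@H](C)NC(C)=O)O | intermediate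
28 | (3R,4R,5S,6S,7R)-7-acetamido-6-(tert-butyldimethylsilyloxy)-3,5-dimethyloct-1-en-4-yl 2-(diethoxyphosphoryl)acetate | C=C[C@@H](C)[C@H]([C@H](C)[C@H](O[Si](C)(C)C(C)(C)C)[C@@H](C)NC(C)=O)OC(=O)CP(=O)(OCC)OCC | intermediate
29 | (1E,3R,4R,5S,6S,7R)-7-acetamido-6-(tert-butyldimethylsilyloxy)-3,5-dimethyl-1-(4,4,5,5-tetramethyl-1,3,2-dioxaborolan-2-yl)oct-1-en-4-yl 2-(diethoxyphosphoryl)acetate | CC1(C)OB(/C=C/[C@@H](C)[C@H]([C@H](C)[C@H](O[Si](C)(C)C(C)(C)C)[C@@H](C)NC(C)=O)OC(=O)CP(=O)(OCC)OCC)OC1(C)C | intermediate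
30 | 19-bromo-(18Z,20E)-diene: core 20 joined at C19 to C20 of 29 (Br cis to C17) | CO[C@@H]1C[C@H](OCc3ccc(OC)cc3)[C@@H]2C=C[C@H](/C=C(Br)/C=C/[C@@H](C)[C@H]([C@H](C)[C@H](O[Si](C)(C)C(C)(C)C)[C@@H](C)NC(C)=O)OC(=O)CP(=O)(OCC)OCC)[C@](C)(CO[Si](C)(C)C(C)(C)C)[C@@H]2C1 | intermediate
31 | 19-methyl-(18E,20E)-diene (7-OTBS, 13α-OPMB, O23 phosphonoacetate, 25-OTBS) | CO[C@@H]1C[C@H](OCc3ccc(OC)cc3)[C@@H]2C=C[C@H](/C=C(C)/C=C/[C@@H](C)[C@H]([C@H](C)[C@H](O[Si](C)(C)C(C)(C)C)[C@@H](C)NC(C)=O)OC(=O)CP(=O)(OCC)OCC)[C@](C)(CO[Si](C)(C)C(C)(C)C)[C@@H]2C1 | intermediate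
32 | 13α-alcohol | CO[C@@H]1C[C@H](O)[C@@H]2C=C[C@H](/C=C(C)/C=C/[C@@H](C)[C@H]([C@H](C)[C@H](O[Si](C)(C)C(C)(C)C)[C@@H](C)NC(C)=O)OC(=O)CP(=O)(OCC)OCC)[C@](C)(CO[Si](C)(C)C(C)(C)C)[C@@H]2C1 | intermediate
33 | 13α-O-[N-(trichloroacetyl)carbamate] | CO[C@@H]1C[C@H](OC(=O)NC(=O)C(Cl)(Cl)Cl)[C@@H]2C=C[C@H](/C=C(C)/C=C/[C@@H](C)[C@H]([C@H](C)[C@H](O[Si](C)(C)C(C)(C)C)[C@@H](C)NC(C)=O)OC(=O)CP(=O)(OCC)OCC)[C@](C)(CO[Si](C)(C)C(C)(C)C)[C@@H]2C1 | intermediate
34 | 13α-carbamate | CO[C@@H]1C[C@H](OC(N)=O)[C@@H]2C=C[C@H](/C=C(C)/C=C/[C@@H](C)[C@H]([C@H](C)[C@H](O[Si](C)(C)C(C)(C)C)[C@@H](C)NC(C)=O)OC(=O)CP(=O)(OCC)OCC)[C@](C)(CO[Si](C)(C)C(C)(C)C)[C@@H]2C1 | intermediate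
35 | C7 primary alcohol | CO[C@@H]1C[C@H](OC(N)=O)[C@@H]2C=C[C@H](/C=C(C)/C=C/[C@@H](C)[C@H]([C@H](C)[C@H](O[Si](C)(C)C(C)(C)C)[C@@H](C)NC(C)=O)OC(=O)CP(=O)(OCC)OCC)[C@](C)(CO)[C@@H]2C1 | intermediate
36 | C7 aldehyde | CO[C@@H]1C[C@H](OC(N)=O)[C@@H]2C=C[C@H](/C=C(C)/C=C/[C@@H](C)[C@H]([C@H](C)[C@H](O[Si](C)(C)C(C)(C)C)[C@@H](C)NC(C)=O)OC(=O)CP(=O)(OCC)OCC)[C@](C)(C=O)[C@@H]2C1 | intermediate
37 | (6E)-C6 pinacol alkenylboronate | CO[C@@H]1C[C@H](OC(N)=O)[C@@H]2C=C[C@H](/C=C(C)/C=C/[C@@H](C)[C@H]([C@H](C)[C@H](O[Si](C)(C)C(C)(C)C)[C@@H](C)NC(C)=O)OC(=O)CP(=O)(OCC)OCC)[C@](C)(/C=C/B3OC(C)(C)C(C)(C)O3)[C@@H]2C1 | intermediate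
38 | but-2-yn-1-ol | CC#CCO | starting material
39 | sodium 2,2-bis(2-methoxyethoxy)-3-methyl-2,5-dihydro-1,2-oxaluminol-2-uide (cyclic alkenylalanate) | [Na+].CC1=CCO[Al-]1(OCCOC)OCCOC | intermediate
40 | (Z)-3-iodobut-2-en-1-ol | OC/C=C(\I)C | intermediate
41 | (Z)-3-iodobut-2-enal | O=C/C=C(\I)C | intermediate
42 | seco compound: O23 (2E,4Z)-5-iodohexa-2,4-dienoate, (6E)-C6 boronate, 13α-carbamate, 25-OTBS | CO[C@@H]1C[C@H](OC(N)=O)[C@@H]2C=C[C@H](/C=C(C)/C=C/[C@@H](C)[C@H]([C@H](C)[C@H](O[Si](C)(C)C(C)(C)C)[C@@H](C)NC(C)=O)OC(=O)/C=C/C=C(C)\I)[C@](C)(/C=C/B3OC(C)(C)C(C)(C)O3)[C@@H]2C1 | intermediate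
43 | 25-O-(tert-butyldimethylsilyl)superstolide A | CO[C@@H]1C[C@H](OC(N)=O)[C@@H]2C=C[C@@H]3/C=C(C)/C=C/[C@@H](C)[C@H]([C@H](C)[C@H](O[Si](C)(C)C(C)(C)C)[C@@H](C)NC(C)=O)OC(=O)/C=C/C=C(C)\C=C\[C@]3(C)[C@@H]2C1 | intermediate
44 | superstolide A | CO[C@@H]1C[C@H](OC(N)=O)[C@@H]2C=C[C@@H]3/C=C(C)/C=C/[C@@H](C)[C@H]([C@H](C)[C@H](O)[C@@H](C)NC(C)=O)OC(=O)/C=C/C=C(C)\C=C\[C@]3(C)[C@@H]2C1 | target

**Count and risks**

Total step count: 34. Longest linear sequence: 23 steps from benzoic acid (steps 1–3, 6–15, 23–29, 32–34).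

Steps most likely to fail:

1. Step 6. The very electron-rich diene may transfer its silyl group to the triflimide counter-ion and start an achiral silyl-cation-catalysed background reaction, which would erode enantiotopic selection; discrimination between the methyl and ester faces may also be incomplete. Fallback (resolution instead of asymmetric catalysis), setting out from 5 and 9 and returning at 12: the cycloaddition is run with ZnCl2 in CH2Cl2 to give the racemic adduct F1 in the same endo, ester-face mode. Desilylation (n-Bu4NF/AcOH) gives the racemic C11 ketone F2, and NaBH4 at −78 °C gives the racemic 11α-alcohol F3. Esterification with (S)-O-methylmandelic acid (carbodiimide, 4-(dimethylamino)pyridine) gives two diastereomers, the mandelate of 12 F4 and the mandelate of the enantiomer of 12 F5, which are separated by chromatography. Methanolysis of F4 (K2CO3, MeOH, 0 °C) returns enantiopure 12.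

2. Step 13. The new C–C bond must form on the concave face next to the quaternary C8, so a [1,2]-shift or simple protonation of the organolithium may outrun the [2,3]-shift. Fallback ([3,3] instead of [2,3] transfer, then one-carbon degradation), setting out from 15 and returning at 19: Johnson–Claisen rearrangement (MeC(OEt)3, cat. EtCO2H, xylene, 140 °C) gives the 17α-(ethoxycarbonylmethyl) C15=C16 alkene F6 with the same suprafacial transfer from C15 to C17. Enolate hydroxylation (KN(SiMe3)2; 2-(phenylsulfonyl)-3-phenyloxaziridine) gives the α-hydroxy ester F7 (both C18 epimers are used). LiAlH4 reduction gives the 1,2-diol F8, and NaIO4 cleavage (THF/H2O) gives aldehyde 19.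

3. Step 33. Ring closure may be slower than oligomerisation or protodeboronation at the boronate next to the quaternary centre. Fallback (ring closure at C2=C3 by olefination instead of at C5–C6 by coupling), setting out from 37 and 40 and returning at 43: intermolecular Suzuki coupling of 37 with iodo alcohol 40 (Pd(PPh3)4, TlOEt, THF/H2O) gives the (4Z,6E)-dienol F9. MnO2 oxidation gives the (4Z,6E)-dienal F10. Intramolecular Horner–Wadsworth–Emmons olefination (LiCl, i-Pr2NEt, MeCN, 1 mM) closes the lactone ring and gives 43.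

Further compounds
F1 | step 6 | racemic adduct (10 and its enantiomer) | CC(C)[Si](C(C)C)(C(C)C)OC1=C[C@H](OCc3ccc(OC)cc3)[C@@H]2C(=O)C=C[C@](C)(C(=O)OC)[C@@H]2C1.CC(C)[Si](C(C)C)(C(C)C)OC1=C[C@@H](OCc3ccc(OC)cc3)[C@H]2C(=O)C=C[C@@](C)(C(=O)OC)[C@H]2C1
F2 | step 6 | racemic C11 ketone (11 and its enantiomer) | O=C1C[C@H](OCc3ccc(OC)cc3)[C@@H]2C(=O)C=C[C@](C)(C(=O)OC)[C@@H]2C1.O=C1C[C@@H](OCc3ccc(OC)cc3)[C@H]2C(=O)C=C[C@@](C)(C(=O)OC)[C@H]2C1
F3 | step 6 | racemic 11α-alcohol (12 and its enantiomer) | O[C@@H]1C[C@H](OCc3ccc(OC)cc3)[C@@H]2C(=O)C=C[C@](C)(C(=O)OC)[C@@H]2C1.O[C@H]1C[C@@H](OCc3ccc(OC)cc3)[C@H]2C(=O)C=C[C@@](C)(C(=O)OC)[C@H]2C1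
F4 | step 6 | (S)-O-methylmandelate of 12 | CO[C@H](C(=O)O[C@@H]1C[C@H](OCc3ccc(OC)cc3)[C@@H]2C(=O)C=C[C@](C)(C(=O)OC)[C@@H]2C1)c1ccccc1
F5 | step 6 | (S)-O-methylmandelate of the enantiomer of 12 | CO[C@H](C(=O)O[C@H]1C[C@@H](OCc3ccc(OC)cc3)[C@H]2C(=O)C=C[C@@](C)(C(=O)OC)[C@H]2C1)c1ccccc1
F6 | step 13 | 17α-(ethoxycarbonylmethyl) C15=C16 alkene | CO[C@@H]1C[C@H](OCc3ccc(OC)cc3)[C@@H]2C=C[C@H](CC(=O)OCC)[C@](C)(CO[Si](C)(C)C(C)(C)C)[C@@H]2C1
F7 | step 13 | α-hydroxy ester (C18 epimers) | CO[C@@H]1C[C@H](OCc3ccc(OC)cc3)[C@@H]2C=C[C@H](C(O)C(=O)OCC)[C@](C)(CO[Si](C)(C)C(C)(C)C)[C@@H]2C1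
F8 | step 13 | 1,2-diol (C18 epimers) | CO[C@@H]1C[C@H](OCc3ccc(OC)cc3)[C@@H]2C=C[C@H](C(O)CO)[C@](C)(CO[Si](C)(C)C(C)(C)C)[C@@H]2C1
F9 | step 33 | (4Z,6E)-dienol with O23 phosphonoacetate | CO[C@@H]1C[C@H](OC(N)=O)[C@@H]2C=C[C@H](/C=C(C)/C=C/[C@@H](C)[C@H]([C@H](C)[C@H](O[Si](C)(C)C(C)(C)C)[C@@H](C)NC(C)=O)OC(=O)CP(=O)(OCC)OCC)[C@](C)(/C=C/C(C)=C\CO)[C@@H]2C1
F10 | step 33 | (4Z,6E)-dienal with O23 phosphonoacetate | CO[C@@H]1C[C@H](OC(N)=O)[C@@H]2C=C[C@H](/C=C(C)/C=C/[C@@H](C)[C@H]([C@H](C)[C@H](O[Si](C)(C)C(C)(C)C)[C@@H](C)NC(C)=O)OC(=O)CP(=O)(OCC)OCC)[C@](C)(/C=C/C(C)=C\C=O)[C@@H]2C1
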